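A direct plan would grow the chain first and close the furan last: tetradecane-1,14-diol A1 would be monobrominated to 14-bromotetradecan-1-ol A2, which would be oxidised to 14-bromotetradecanal A3 and treated with a vinyl Grignard reagent to give 16-bromohexadec-1-en-3-ol A4.
Palladium-catalysed addition of A4 to an alkoxyallene would give the mixed acrolein acetal A5; the dianion of hex-5-ynoic acid A6 would displace its bromide and the carboxylate would be methylated in the same flask to diene ester A7.
Ring-closing metathesis of A7 and acid-promoted loss of methanol would give methyl 19-(furan-2-yl)nonadec-5-ynoate A8, and saponification of A8 would give the target acid.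
Weak step, the furan ring closure by diene metathesis: three operations (vinyl addition, acetal formation, metathesis/aromatisation), two precious-metal catalysts, high dilution and two stereocentres set only to be erased, all for a monosubstituted furan, with an internal alkyne in the substrate that invites enyne metathesis.
Weak step, the chain coupling by acetylide SN2: the alkynoate dianion is a strong base, the long-chain primary bromide is a sluggish electrophile that can also eliminate, HMPA is needed, and an acid-labile acetal is carried through it.
Weak step, the ester detour: methylation and later saponification build nothing, and they follow a statistical monobromination and a redox change at the front.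

**Retrosynthetic overview**
The feature used is C1–C6 of the target, HO2C–(CH2)3–C≡C–: carboxyl carbon C1 and alkyne carbon C5 stand 1,5 to each other, the retron of a Grob-type ring fragmentation. C1–C6 are the six ring carbons of cyclohexane-1,3-dione, with C6 the carbon between the two carbonyl groups.
Key disconnection: the C5≡C6 triple bond and the open C1 terminus are traced back to vinylogous acyl triflate 10. Hydride-triggered cleavage of the ring bond joining the future C1 and C6 makes both at once, and one oxidation then gives the acid.
The C6–C7 bond comes from reductive alkylation of cyclohexane-1,3-dione with aldehyde 6. The C19–furan bond comes from alkylation of 2-lithiofuran with 1,12-dibromododecane, and the thirteenth methylene (C7) from DMF.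
Ring order: no ring is closed. The furan is bought as furan, and the only ring event is the opening of the carbocycle. The target has no stereocentre.
This avoids a furan construction, metathesis beside an alkyne, acetylide SN2 with HMPA, and any protecting group or ester; the alkyne appears only in the second-to-last step.

Key step: step 5

Remark: dione 9 is drawn as the diketone although it should exist largely as its enol; 11 holds one stereocentre, is formed racemic and loses it in the same flask.

Step 1
Reactants: 1 furan; 2 1,12-dibromododecane
Product: 4 2-(12-bromododecyl)furan, via 2-lithiofuran 3 (not isolated)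
Conditions: n-BuLi (1.0 equiv), THF, −78 to 0 °C; then added to 2 (3 equiv), THF/DMPU, 0 °C to rt
Reagents that add atoms: none
Why: Furan is metalated at C2 next to the ring oxygen and the 2-furyllithium displaces one bromide of the dibromide by SN2 (lithiation/alkylation of furan); the threefold excess of 2, which can be recovered, should hold down double substitution.

Step 2
Reactants: 4 2-(12-bromododecyl)furan
Product: 6 13-(furan-2-yl)tridecanal, via Grignard reagent 5 (not isolated)
Conditions: Mg (1.5 equiv), I2 (cat.), THF, 45 °C; then DMF (1.5 equiv), 0 °C to rt; aq. NH4Cl
Reagents that add atoms: N,N-dimethylformamide, CN(C)C=O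
Why: Bouveault aldehyde synthesis, in which the primary alkylmagnesium bromide adds once to DMF and the tetrahedral magnesium hemiaminal salt survives until the mild aqueous quench releases the aldehyde (the future C7), while the furan is inert to the Grignard reagent.

Step 3
Reactants: 6 13-(furan-2-yl)tridecanal; 7 cyclohexane-1,3-dione
Product: 9 2-[13-(furan-2-yl)tridecyl]cyclohexane-1,3-dione, via alkylidene dione 8 (not isolated)
Conditions: 7 (1.0 equiv), Hantzsch ester (1.05 equiv), L-proline (10 mol%), CH2Cl2, rt
Reagents that add atoms: none
Why: Organocatalytic three-component reductive alkylation, in which proline-catalysed Knoevenagel condensation gives the very electrophilic alkylidene dione 8 that is reduced at once by conjugate hydride transfer from the Hantzsch ester, so the C6–C7 bond is made by C-alkylation only, without O-alkylation and before a second dione can add.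

Step 4
Reactants: 9 2-[13-(furan-2-yl)tridecyl]cyclohexane-1,3-dione
Product: 10 2-[13-(furan-2-yl)tridecyl]-3-oxocyclohex-1-en-1-yl trifluoromethanesulfonate
Conditions: Tf2O (1.2 equiv), pyridine (2 equiv), CH2Cl2, −78 to 0 °C
Reagents that add atoms: trifluoromethanesulfonic anhydride, O=S(=O)(OS(=O)(=O)C(F)(F)F)C(F)(F)F
Why: O-Sulfonylation of the enol of the symmetric 1,3-dione (either oxygen gives the same vinylogous acyl triflate) is fast at low temperature, where pyridine-buffered Tf2O should not touch the 2-alkylfuran.

Step 5
Reactants: 10 2-[13-(furan-2-yl)tridecyl]-3-oxocyclohex-1-en-1-yl trifluoromethanesulfonate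
Product: 13 19-(furan-2-yl)nonadec-5-yn-1-ol, via lithium alkoxide 11 (not isolated), via 19-(furan-2-yl)nonadec-5-ynal 12 (not isolated)
Conditions: LiBHEt3 (2.5 equiv), THF, −78 °C; then 60 °C; aq. NH4Cl
Reagents that add atoms: none
Why: Hydride adds 1,2 to the ring carbonyl (the future C1) at −78 °C to give lithium alkoxide 11; on warming the alkoxide collapses to a carbonyl group while the ring bond from the carbinol carbon to the alkyl-bearing olefinic carbon (future C6) breaks and triflate leaves from the other olefinic carbon (future C5), a Grob-type fragmentation that forms C5≡C6 and releases ynal 12, which the second equivalent of hydride reduces in the flask to alkynol 13. The closest known reaction type is the tandem nucleophilic addition/carbon–carbon bond cleavage of cyclic vinylogous acyl triflates made from 2-alkylcyclohexane-1,3-diones, known with organolithium, Grignard, amide and hydride triggers and related to the Eschenmoser–Tanabe fragmentation. No ring is closed: the six-membered carbocycle is opened and its six carbons become C1–C6 of the chain. No stereocentre remains, since the carbinol centre of 11 is formed racemic and disappears in the fragmentation. The step needs 1,2- rather than 1,4-addition of hydride and carbon–carbon cleavage rather than loss of the triflate by attack at sulfur; the hard hydride at low temperature, the anti-periplanar arrangement of the breaking ring bond and the C–OTf bond across the ring double bond, and the very good leaving group should secure this, while the furan and the new internal alkyne are inert to the borohydride.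

Step 6
Reactants: 13 19-(furan-2-yl)nonadec-5-yn-1-ol
Product: 14 19-(furan-2-yl)nonadec-5-ynoic acid
Conditions: TEMPO (20 mol%), PhI(OAc)2 (2.2 equiv), MeCN/H2O (1:1), 0 °C to rt; extraction at pH 4
Reagents that add atoms: water, O
Why: Oxoammonium (TEMPO) oxidation of the primary alcohol to the aldehyde, whose hydrate is oxidised further to the carboxylic acid in the aqueous medium with PhI(OAc)2 as terminal oxidant; no electrophilic halogen, peracid or strong acid is present, so the 2-alkylfuran and the internal alkyne should survive.

**Compound list**
1 | furan | c1ccoc1 | starting material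
2 | 1,12-dibromododecane | BrCCCCCCCCCCCCBr | starting material
3 | 2-lithiofuran | [Li]c1ccco1 | intermediate
4 | 2-(12-bromododecyl)furan | BrCCCCCCCCCCCCc1ccco1 | intermediate
5 | [12-(furan-2-yl)dodecyl]magnesium bromide | Br[Mg]CCCCCCCCCCCCc1ccco1 | intermediate
6 | 13-(furan-2-yl)tridecanal | O=CCCCCCCCCCCCCc1ccco1 | intermediate
7 | cyclohexane-1,3-dione | O=C1CCCC(=O)C1 | starting material
8 | 2-[13-(furan-2-yl)tridecylidene]cyclohexane-1,3-dione | O=C1CCCC(=O)C1=CCCCCCCCCCCCCc1ccco1 | intermediate
9 | 2-[13-(furan-2-yl)tridecyl]cyclohexane-1,3-dione | O=C1CCCC(=O)C1CCCCCCCCCCCCCc1ccco1 | intermediate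
10 | 2-[13-(furan-2-yl)tridecyl]-3-oxocyclohex-1-en-1-yl trifluoromethanesulfonate | O=C1CCCC(OS(=O)(=O)C(F)(F)F)=C1CCCCCCCCCCCCCc1ccco1 | intermediate
11 | lithium 2-[13-(furan-2-yl)tridecyl]-3-(trifluoromethanesulfonyloxy)cyclohex-2-en-1-olate (racemic) | [Li+].[O-]C1CCCC(OS(=O)(=O)C(F)(F)F)=C1CCCCCCCCCCCCCc1ccco1 | intermediate
12 | 19-(furan-2-yl)nonadec-5-ynal | O=CCCCC#CCCCCCCCCCCCCCc1ccco1 | intermediate
13 | 19-(furan-2-yl)nonadec-5-yn-1-ol | OCCCCC#CCCCCCCCCCCCCCc1ccco1 | intermediate
14 | 19-(furan-2-yl)nonadec-5-ynoic acid | O=C(O)CCCC#CCCCCCCCCCCCCCc1ccco1 | target

**Totals**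
Total step count: 6. Longest linear sequence: 6 steps (from furan).

**Steps most likely to fail**

Step 5 (fragmentation). Hydride could be delivered in the conjugate sense or attack sulfur, returning enone or dione instead of the 1,2-adduct, and the secondary alkoxide could fragment only sluggishly. The fallback is an Eschenmoser–Tanabe fragmentation and sets out from dione 9. Heating 9 with 2-methylpropan-1-ol and catalytic TsOH in toluene with removal of water would give the vinylogous ester 2-[13-(furan-2-yl)tridecyl]-3-(2-methylpropoxy)cyclohex-2-en-1-one F1. Reduction with LiAlH4 in Et2O at 0 °C and work-up with dilute HCl would give 2-[13-(furan-2-yl)tridecyl]cyclohex-2-en-1-one F2. Epoxidation with H2O2/NaOH in MeOH at 0 °C would give racemic 1-[13-(furan-2-yl)tridecyl]-7-oxabicyclo[4.1.0]heptan-2-one F3. Treatment with 2,4-dinitrobenzenesulfonylhydrazide and pyridine in THF at 0 °C to rt would form N'-{1-[13-(furan-2-yl)tridecyl]-7-oxabicyclo[4.1.0]heptan-2-ylidene}-2,4-dinitrobenzenesulfonohydrazide F4, which should lose nitrogen and the sulfinate in the flask to give ynal 12, here isolated. The fallback comes back to the route at 12, which would be oxidised to 14 with Ag2O in aqueous NaOH/EtOH.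

Step 6 (oxidation). The oxoammonium salt or the trivalent iodine reagent could attack the electron-rich furan ring and open it oxidatively before the aldehyde hydrate is consumed. The fallback sets out from 13 and changes the oxidant class in two stages. Dess–Martin periodinane with NaHCO3 in CH2Cl2 would give ynal 12, which would be isolated. Ag2O (from AgNO3 and NaOH) in aqueous EtOH would then oxidise it under basic conditions, in the way furan-2-carbaldehyde is converted to its acid. The fallback comes back at 14 and makes no new compound.

Step 1 (furan alkylation). Double substitution of the dibromide and elimination by the basic furyllithium could erode the mono-alkylation. The fallback sets out from 1 and uses a monofunctional electrophile. 2-Lithiofuran 3 would be alkylated with commercial 12-bromododec-1-ene to give 2-(dodec-11-en-1-yl)furan F5. Linear-selective hydroformylation (Rh(acac)(CO)2, BiPhePhos, CO/H2, toluene, 80 °C) would then add the last carbon and come back to the route at aldehyde 6, bypassing 4 and 5.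

**Further compounds**
F1 | step 5 | 2-[13-(furan-2-yl)tridecyl]-3-(2-methylpropoxy)cyclohex-2-en-1-one | CC(C)COC1=C(CCCCCCCCCCCCCc2ccco2)C(=O)CCC1
F2 | step 5 | 2-[13-(furan-2-yl)tridecyl]cyclohex-2-en-1-one | O=C1CCCC=C1CCCCCCCCCCCCCc1ccco1
F3 | step 5 | 1-[13-(furan-2-yl)tridecyl]-7-oxabicyclo[4.1.0]heptan-2-one (racemic) | O=C1CCCC2OC12CCCCCCCCCCCCCc1ccco1
F4 | step 5 | N'-{1-[13-(furan-2-yl)tridecyl]-7-oxabicyclo[4.1.0]heptan-2-ylidene}-2,4-dinitrobenzenesulfonohydrazide (racemic) | O=S(=O)(NN=C1CCCC2OC12CCCCCCCCCCCCCc1ccco1)c1ccc(cc1[N+](=O)[O-])[N+](=O)[O-]
F0 | step 6 | none | none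
F5 | step 1 | 2-(dodec-11-en-1-yl)furan | C=CCCCCCCCCCCc1ccco1
A1 | direct plan | tetradecane-1,14-diol | OCCCCCCCCCCCCCCO
A2 | direct plan | 14-bromotetradecan-1-ol | OCCCCCCCCCCCCCCBr
A3 | direct plan | 14-bromotetradecanal | O=CCCCCCCCCCCCCCBr
A4 | direct plan | 16-bromohexadec-1-en-3-ol (racemic) | C=CC(O)CCCCCCCCCCCCCBr
A5 | direct plan | 16-bromo-3-(1-methoxyprop-2-enyloxy)hexadec-1-ene (racemic, both diastereomers) | C=CC(OC(OC)C=C)CCCCCCCCCCCCCBr
A6 | direct plan | hex-5-ynoic acid | C#CCCCC(=O)O
A7 | direct plan | methyl 20-(1-methoxyprop-2-enyloxy)docos-21-en-5-ynoate (racemic, both diastereomers) | COC(=O)CCCC#CCCCCCCCCCCCCCC(C=C)OC(OC)C=C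
A8 | direct plan | methyl 19-(furan-2-yl)nonadec-5-ynoate | COC(=O)CCCC#CCCCCCCCCCCCCCc1ccco1
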